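The route rests on disconnecting the C4–C4a bond of the middle flavan unit. Its C4 is a diarylmethine next to the C3 carbinol, so both can come from a trans C3–C4 epoxide whose C4 carries C8 of the lower unit. In one Lewis-acid operation, ring A of an aryl ether tethered through O1–C2 opens this epoxide at C4. This forges C4–C4a, closes ring C of the middle unit and sets the 3,4-trans relationship, and it frees the C3 hydroxyl for the last gallate. The precursor is the threo epoxy aryl ether 15, joined by Mitsunobu inversion from an erythro epoxy alcohol (lower unit) and a 4β-aryl epicatechin gallate phenol (upper unit).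

Key step: step 11

Remarks on the chemistry
- Assumption: 3,4,5-tris(benzyloxy)benzoic acid (7), 3',4'-bis(benzyloxy)acetophenone (5) and 3,5-bis(benzyloxy)phenol (13) are bought as such; they are the benzyl ethers of gallic acid, 3',4'-dihydroxyacetophenone and phloroglucinol.
- The etherification inverts the future C2, so the carbinol in front of 15 must be erythro to the epoxide oxygen; a threo carbinol would end as a 2,3-trans middle unit. The erythro alcohol is therefore made by chelation-controlled reduction of a trans-epoxy ketone.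
- Epoxides 9, 10 and 15 carry the trioxygenated ring A of the lower unit on the oxirane and are acid-labile. They are made and handled under basic or neutral conditions and purified on triethylamine-deactivated silica, and 15 is cyclised without storage.
- The lower-unit gallate is attached only after the hydroxide-mediated condensation. All phenols are benzyl ethers, so one hydrogenolysis ends the synthesis.

Step 1
Reactants: 1 (−)-epicatechin
Product: 2 5,7,3',4'-tetra-O-benzyl-(−)-epicatechin
Conditions: BnBr (4.4 equiv), K2CO3, DMF, 0 °C → rt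
Reagents that add atoms: benzyl bromide, BrCc1ccccc1
Why: Williamson O-benzylation should take place only at the four phenols, which carbonate deprotonates while the C3 alcohol stays protonated, and the mild base at or below room temperature avoids epimerisation at C2.

Step 2
Reactants: 2 5,7,3',4'-tetra-O-benzyl-(−)-epicatechin
Product: 4 8-formyl-5,7,3',4'-tetra-O-benzylepicatechin, via bis(iminium) salt 3 (not isolated)
Conditions: POCl3 (3 equiv), DMF, 0 °C → rt; then 2 M NaOH, THF, rt
Reagents that add atoms: N,N-dimethylformamide, CN(C)C=O; water (from aqueous NaOH), O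
Why: Vilsmeier–Haack formylation should go to C8 of the phloroglucinol-type ring A, which is flanked by the pyran oxygen and one benzyloxy group and is the site where this ether is known to be halogenated, whereas C6 lies between two benzyloxy groups; the C3 hydroxyl is tied up in 3 as its O-formiminium group and is released, like the aldehyde, by the hydroxide work-up.

Step 3
Reactants: 4 8-formyl-5,7,3',4'-tetra-O-benzylepicatechin; 5 3',4'-bis(benzyloxy)acetophenone
Product: 6 (E)-enone with free lower-unit C3 hydroxyl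
Conditions: KOH (50% aq), EtOH/THF, rt
Reagents that add atoms: none
Why: Claisen–Schmidt condensation of the non-enolisable aldehyde with the aryl methyl ketone should end, after E1cB loss of water, at the conjugated E-enone, the benzyl ethers and the C2 and C3 centres being inert to hydroxide at room temperature.

Step 4
Reactants: 6 (E)-enone with free C3 hydroxyl; 7 3,4,5-tris(benzyloxy)benzoic acid
Product: 8 (E)-enone 3-O-(tri-O-benzylgallate)
Conditions: DCC, DMAP, CH2Cl2, rt
Reagents that add atoms: none
Why: Steglich esterification acylates the only free hydroxyl through the acylpyridinium ion, and placing it after the hydroxide-mediated condensation keeps the gallate away from saponifying conditions.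

Step 5
Reactants: 8 (E)-enone 3-O-(tri-O-benzylgallate)
Product: 9 (2R,3S)-trans-epoxy ketone
Conditions: poly-L-leucine (immobilised), urea–H2O2, DBU, THF, rt
Reagents that add atoms: hydrogen peroxide (as its urea adduct), OO
Why: Juliá–Colonna epoxidation, a peptide-controlled Weitz–Scheffer reaction, adds hydroperoxide to the β-carbon and closes the enolate onto oxygen to give the trans-epoxide, and poly-L-leucine is known to deliver the (2R,3S) oxide from chalcones, a preference the remote flavan stereocentres should not override; the basic medium preserves the acid-labile epoxide.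

Step 6
Reactants: 9 (2R,3S)-trans-epoxy ketone
Product: 10 erythro epoxy alcohol, (S)-carbinol
Conditions: Zn(BH4)2, Et2O/THF, −78 → −30 °C; aq NaHCO3
Reagents that add atoms: none
Why: Chelation-controlled hydride reduction, in which zinc bridges the carbonyl and epoxide oxygens and hydride enters from the face away from the aryl-bearing epoxide carbon, should give the erythro (anti) epoxy alcohol with the (S) carbinol without touching the ester.

Step 7
Reactants: 2 5,7,3',4'-tetra-O-benzyl-(−)-epicatechin
Product: 11 4β-(2-ethoxyethoxy)-5,7,3',4'-tetra-O-benzylepicatechin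
Conditions: DDQ (2 equiv), 2-ethoxyethanol, CH2Cl2, rt
Reagents that add atoms: 2-ethoxyethanol, CCOCCO
Why: DDQ abstracts hydride from the benzylic C4 activated by the ring A oxygens and the resulting quinone methide cation is captured by the alcohol trans to the C3 hydroxyl, a known oxidative C4 etherification of benzylated flavan-3-ols that sets the 4β configuration.

Step 8
Reactants: 11 4β-(2-ethoxyethoxy)-5,7,3',4'-tetra-O-benzylepicatechin; 7 3,4,5-tris(benzyloxy)benzoic acid
Product: 12 4β-(2-ethoxyethoxy)-5,7,3',4'-tetra-O-benzylepicatechin 3-O-(tri-O-benzylgallate)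
Conditions: DCC, DMAP, CH2Cl2, rt
Reagents that add atoms: none
Why: Steglich esterification of the only hydroxyl proceeds under neutral conditions that leave the acid-labile C4 ether intact.

Step 9
Reactants: 12 4β-(2-ethoxyethoxy) gallate; 13 3,5-bis(benzyloxy)phenol
Product: 14 upper-unit phenol, 4β-[2,4-bis(benzyloxy)-6-hydroxyphenyl]-5,7,3',4'-tetra-O-benzylepicatechin 3-O-(tri-O-benzylgallate)
Conditions: TMSOTf (0.2 equiv), 13 (4 equiv), CH2Cl2, −78 → −40 °C
Reagents that add atoms: none
Why: TMSOTf ionises the C4 ether to the flavan-4-yl cation and Friedel–Crafts alkylation of the phenol follows at the ortho carbon between the hydroxyl and one benzyloxy group, since the carbon between two benzyloxy groups is shielded as C6 is in benzylated flavan nucleophiles, while the axial C3 gallate blocks the α-face so that the arene enters β and the new C4 centre is 3,4-trans; excess phenol suppresses double alkylation.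

Step 10
Reactants: 10 erythro epoxy alcohol; 14 upper-unit phenol
Product: 15 threo epoxy aryl ether, (R)-configured ether carbon
Conditions: PPh3, DIAD, toluene, 0 °C → rt
Reagents that add atoms: none
Why: Mitsunobu etherification should displace the activated benzylic oxygen by the phenol in an SN2 sense, so the (S) carbinol becomes the (R) ether carbon (the future C2) and the erythro alcohol becomes the threo ether needed for a 2,3-cis unit, the nearly neutral medium sparing the epoxide and the esters.

Step 11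
Reactants: 15 threo epoxy aryl ether
Product: 16 benzyl-protected trimer with gallates on the upper and lower units and free C3 hydroxyl on the middle unit
Conditions: BF3·OEt2 (0.3 equiv), CH2Cl2 (0.005 M), −78 °C; Et3N quench
Reagents that add atoms: none
Why: BF3 coordinates the epoxide oxygen and the C4–O bond, benzylic to the 2,4,6-trioxygenated ring A of the lower unit, stretches; the tethered ring A of the middle unit, a phloroglucinol triether, attacks C4 from the face opposite the leaving oxygen through its only unsubstituted ortho carbon, and rearomatisation completes the C4–C4a bond. The closest known reaction type is the acid-promoted intramolecular Friedel–Crafts epoxy–arene cyclisation of aryl glycidyl-type ethers to trans-4-substituted chroman-3-ols. Ring C of the middle unit closes in 6-endo mode at the epoxide, because the 5-exo path would need attack at the non-benzylic C3. The new stereocentre C4 is set by inversion of the trans-epoxide, which gives the 3,4-trans (4β) arrangement, and a fully ionised C4 cation should converge on the same isomer because the arene then approaches anti to the C3 oxygen. C2 and C3 are carried over unchanged from 15. The step needs opening at C4 and not C3, secured by the electron-rich lower ring A, and ring closure faster than hydride shift or intermolecular arylation, secured by the nucleophilic tethered ring, the blocked C8, low temperature and high dilution.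

Step 12
Reactants: 16 protected trimer with free middle C3 hydroxyl; 7 3,4,5-tris(benzyloxy)benzoic acid
Product: 17 per-O-benzyl procyanidin C1 3,3',3''-tri-O-gallate
Conditions: DCC, DMAP, CH2Cl2, rt → 40 °C
Reagents that add atoms: none
Why: Steglich esterification acylates the single remaining hydroxyl, the hindered axial C3–OH of the middle unit, for which an excess of the activated acid and DMAP and gentle warming are planned.

Step 13
Reactants: 17 per-O-benzyl procyanidin C1 3,3',3''-tri-O-gallate
Product: 18 procyanidin C1 3,3',3''-tri-O-gallate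
Conditions: H2 (1 atm), Pd(OH)2/C, THF/MeOH/H2O, rt
Reagents that add atoms: none
Why: Catalytic hydrogenolysis cleaves all twenty-one benzyl ethers to toluene while the gallate esters, the interflavan bonds and every stereocentre are untouched, and the aqueous co-solvent keeps the polyphenol in solution.

Compound list
1 | (−)-epicatechin, (2R,3R) | Oc1cc(O)c2c(c1)O[C@H](c1ccc(O)c(O)c1)[C@H](O)C2 | starting material
2 | 5,7,3',4'-tetra-O-benzyl-(−)-epicatechin, (2R,3R) | c2c(OCc9ccccc9)cc(OCc9ccccc9)c3c2O[C@H](c6ccc(OCc9ccccc9)c(OCc9ccccc9)c6)[C@H](O)C3 | intermediate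
3 | bis(iminium) salt of 2: C8 dimethyliminiomethyl and C3 O-dimethyliminiomethyl groups, written as the dichloride | C[N+](C)=Cc2c(OCc9ccccc9)cc(OCc9ccccc9)c3c2O[C@H](c6ccc(OCc9ccccc9)c(OCc9ccccc9)c6)[C@H](OC=[N+](C)C)C3.[Cl-].[Cl-] | intermediate (not isolated)
4 | 8-formyl-5,7,3',4'-tetra-O-benzylepicatechin, (2R,3R) | O=Cc2c(OCc9ccccc9)cc(OCc9ccccc9)c3c2O[C@H](c6ccc(OCc9ccccc9)c(OCc9ccccc9)c6)[C@H](O)C3 | intermediate
5 | 3',4'-bis(benzyloxy)acetophenone | CC(=O)c6ccc(OCc9ccccc9)c(OCc9ccccc9)c6 | starting material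
6 | (E)-1-[3,4-bis(benzyloxy)phenyl]-3-(tetra-O-benzylepicatechin-8-yl)prop-2-en-1-one, lower-unit C3 hydroxyl free | O=C(/C=C/c2c(OCc9ccccc9)cc(OCc9ccccc9)c3c2O[C@H](c6ccc(OCc9ccccc9)c(OCc9ccccc9)c6)[C@H](O)C3)c6ccc(OCc9ccccc9)c(OCc9ccccc9)c6 | intermediate
7 | 3,4,5-tris(benzyloxy)benzoic acid | OC(=O)c7cc(OCc9ccccc9)c(OCc9ccccc9)c(OCc9ccccc9)c7 | starting material
8 | (E)-enone 6 as its 3-O-[3,4,5-tris(benzyloxy)benzoate] | O=C(/C=C/c2c(OCc9ccccc9)cc(OCc9ccccc9)c3c2O[C@H](c6ccc(OCc9ccccc9)c(OCc9ccccc9)c6)[C@H](OC(=O)c7cc(OCc9ccccc9)c(OCc9ccccc9)c(OCc9ccccc9)c7)C3)c6ccc(OCc9ccccc9)c(OCc9ccccc9)c6 | intermediate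
9 | [3,4-bis(benzyloxy)phenyl] (2R,3S)-3-(lower-unit C8)oxiran-2-yl ketone, trans-epoxide | O=C(c6ccc(OCc9ccccc9)c(OCc9ccccc9)c6)[C@@H]1O[C@H]1c2c(OCc9ccccc9)cc(OCc9ccccc9)c3c2O[C@H](c6ccc(OCc9ccccc9)c(OCc9ccccc9)c6)[C@H](OC(=O)c7cc(OCc9ccccc9)c(OCc9ccccc9)c(OCc9ccccc9)c7)C3 | intermediate
10 | (S)-[3,4-bis(benzyloxy)phenyl][(2S,3S)-3-(lower-unit C8)oxiran-2-yl]methanol, erythro, trans-epoxide | O[C@@H](c6ccc(OCc9ccccc9)c(OCc9ccccc9)c6)[C@@H]1O[C@H]1c2c(OCc9ccccc9)cc(OCc9ccccc9)c3c2O[C@H](c6ccc(OCc9ccccc9)c(OCc9ccccc9)c6)[C@H](OC(=O)c7cc(OCc9ccccc9)c(OCc9ccccc9)c(OCc9ccccc9)c7)C3 | intermediate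
11 | 4β-(2-ethoxyethoxy)-5,7,3',4'-tetra-O-benzylepicatechin (2,3-cis, 3,4-trans) | CCOCCO[C@H]3c4c(OCc9ccccc9)cc(OCc9ccccc9)cc4O[C@H](c6ccc(OCc9ccccc9)c(OCc9ccccc9)c6)[C@@H]3O | intermediate
12 | 11 as its 3-O-[3,4,5-tris(benzyloxy)benzoate] | CCOCCO[C@H]3c4c(OCc9ccccc9)cc(OCc9ccccc9)cc4O[C@H](c6ccc(OCc9ccccc9)c(OCc9ccccc9)c6)[C@@H]3OC(=O)c7cc(OCc9ccccc9)c(OCc9ccccc9)c(OCc9ccccc9)c7 | intermediate
13 | 3,5-bis(benzyloxy)phenol | Oc1cc(OCc9ccccc9)cc(OCc9ccccc9)c1 | starting material
14 | 4β-[2,4-bis(benzyloxy)-6-hydroxyphenyl]-5,7,3',4'-tetra-O-benzylepicatechin 3-O-[3,4,5-tris(benzyloxy)benzoate] (3,4-trans) | Oc1cc(OCc9ccccc9)cc(OCc9ccccc9)c1[C@H]3c4c(OCc9ccccc9)cc(OCc9ccccc9)cc4O[C@H](c6ccc(OCc9ccccc9)c(OCc9ccccc9)c6)[C@@H]3OC(=O)c7cc(OCc9ccccc9)c(OCc9ccccc9)c(OCc9ccccc9)c7 | intermediate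
15 | threo epoxy aryl ether: phenol oxygen of 14 on the (R)-configured benzylic carbon that bears the 3,4-bis(benzyloxy)phenyl group, next to the trans-epoxide whose far carbon carries C8 of the lower-unit gallate | c9ccccc9COc6ccc(cc6OCc9ccccc9)[C@@H](Oc1cc(OCc9ccccc9)cc(OCc9ccccc9)c1[C@H]3c4c(OCc9ccccc9)cc(OCc9ccccc9)cc4O[C@H](c6ccc(OCc9ccccc9)c(OCc9ccccc9)c6)[C@@H]3OC(=O)c7cc(OCc9ccccc9)c(OCc9ccccc9)c(OCc9ccccc9)c7)[C@@H]1O[C@H]1c2c(OCc9ccccc9)cc(OCc9ccccc9)c3c2O[C@H](c6ccc(OCc9ccccc9)c(OCc9ccccc9)c6)[C@H](OC(=O)c7cc(OCc9ccccc9)c(OCc9ccccc9)c(OCc9ccccc9)c7)C3 | intermediate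
16 | benzyl-protected epicatechin gallate-(4β→8)-epicatechin-(4β→8)-epicatechin gallate, middle C3 hydroxyl free | O[C@@H]1[C@@H](c2c(OCc9ccccc9)cc(OCc9ccccc9)c3c2O[C@H](c6ccc(OCc9ccccc9)c(OCc9ccccc9)c6)[C@H](OC(=O)c7cc(OCc9ccccc9)c(OCc9ccccc9)c(OCc9ccccc9)c7)C3)c2c(OCc9ccccc9)cc(OCc9ccccc9)c([C@H]3c4c(OCc9ccccc9)cc(OCc9ccccc9)cc4O[C@H](c6ccc(OCc9ccccc9)c(OCc9ccccc9)c6)[C@@H]3OC(=O)c7cc(OCc9ccccc9)c(OCc9ccccc9)c(OCc9ccccc9)c7)c2O[C@@H]1c6ccc(OCc9ccccc9)c(OCc9ccccc9)c6 | intermediate
17 | per-O-benzyl procyanidin C1 3,3',3''-tri-O-gallate (twenty-one benzyl ethers) | O=C(O[C@@H]1[C@@H](c2c(OCc9ccccc9)cc(OCc9ccccc9)c3c2O[C@H](c6ccc(OCc9ccccc9)c(OCc9ccccc9)c6)[C@H](OC(=O)c7cc(OCc9ccccc9)c(OCc9ccccc9)c(OCc9ccccc9)c7)C3)c2c(OCc9ccccc9)cc(OCc9ccccc9)c([C@H]3c4c(OCc9ccccc9)cc(OCc9ccccc9)cc4O[C@H](c6ccc(OCc9ccccc9)c(OCc9ccccc9)c6)[C@@H]3OC(=O)c7cc(OCc9ccccc9)c(OCc9ccccc9)c(OCc9ccccc9)c7)c2O[C@@H]1c6ccc(OCc9ccccc9)c(OCc9ccccc9)c6)c7cc(OCc9ccccc9)c(OCc9ccccc9)c(OCc9ccccc9)c7 | intermediate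
18 | procyanidin C1 3,3',3''-tri-O-gallate | O=C(O[C@@H]1[C@@H](c2c(O)cc(O)c3c2O[C@H](c2ccc(O)c(O)c2)[C@H](OC(=O)c2cc(O)c(O)c(O)c2)C3)c2c(O)cc(O)c([C@H]3c4c(O)cc(O)cc4O[C@H](c4ccc(O)c(O)c4)[C@@H]3OC(=O)c3cc(O)c(O)c(O)c3)c2O[C@@H]1c1ccc(O)c(O)c1)c1cc(O)c(O)c(O)c1 | target

Total step count: 13. Longest linear sequence: 10 steps (steps 1–6 and 10–13); steps 7–9 build the upper-unit phenol in parallel.

Steps most likely to fail

Step 11. The epoxide may open without the intended ring closure: a 1,2-hydride shift from C3 to the C4 cation (Meinwald rearrangement), ipso attack at the substituted ortho carbon with expulsion of the upper unit, or intermolecular arylation at high concentration would all divert material. The fallback gives up the epoxide and builds the interflavan bonds by the classical flavan-4-yl cation chain extension. It sets out from 2: Steglich esterification with 7 gives 5,7,3',4'-tetra-O-benzylepicatechin 3-O-(tri-O-benzylgallate) F1. TMSOTf-catalysed condensation of 12 with an excess of F1 at −78 °C gives the benzyl-protected (4β→8) dimer digallate F2. A second TMSOTf condensation of 12 with F2, at C8 of its upper unit, gives the fully protected trigallate, and the route is rejoined at 17.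

Step 10. Displacement by the ortho-substituted, bulky phenol may be slow, which would let the activated benzylic oxyphosphonium ionise (loss of configuration at C2, migration of the epoxide) or eliminate. The fallback changes the order of events so that the etherification uses a small phenol and the upper unit is attached last. It sets out from 10: Mitsunobu reaction with 13 gives the simpler threo epoxy aryl ether F3, whose two ortho carbons are equivalent. BF3·OEt2 cyclisation of the kind used in step 11 gives the middle–lower dimer with free C3 hydroxyl and free C8, F4. TMSOTf condensation of 12 with F4 at that C8 rejoins the route at 16.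

Step 5. Conjugate addition of hydroperoxide to this donor-substituted enone with a doubly ortho-substituted β-aryl group may be slow, and facial discrimination by the peptide may be poor. The fallback sets the carbinol first and the epoxide second, and it sets out from 8. Catecholborane with 2-methyl-CBS-oxazaborolidine, using the enantiomer that gives the (R)-carbinol, should give the (R,E)-allylic alcohol F5. Sharpless asymmetric epoxidation follows with Ti(OiPr)4, L-(+)-diisopropyl tartrate and TBHP over 4 Å molecular sieves in CH2Cl2 at −20 °C. It is matched for the (R)-carbinol, erythro-selective and blind to any (S)-epimer, and should give the erythro epoxy alcohol, rejoining the route at 10.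

Further compounds
F1 | step 11 | 5,7,3',4'-tetra-O-benzylepicatechin 3-O-[3,4,5-tris(benzyloxy)benzoate] | c2c(OCc9ccccc9)cc(OCc9ccccc9)c3c2O[C@H](c6ccc(OCc9ccccc9)c(OCc9ccccc9)c6)[C@H](OC(=O)c7cc(OCc9ccccc9)c(OCc9ccccc9)c(OCc9ccccc9)c7)C3
F2 | step 11 | benzyl-protected epicatechin gallate-(4β→8)-epicatechin gallate (protected procyanidin B2 3,3'-di-O-gallate) | O=C(O[C@@H]1[C@@H](c2c(OCc9ccccc9)cc(OCc9ccccc9)c3c2O[C@H](c6ccc(OCc9ccccc9)c(OCc9ccccc9)c6)[C@H](OC(=O)c7cc(OCc9ccccc9)c(OCc9ccccc9)c(OCc9ccccc9)c7)C3)c2c(OCc9ccccc9)cc(OCc9ccccc9)cc2O[C@@H]1c6ccc(OCc9ccccc9)c(OCc9ccccc9)c6)c7cc(OCc9ccccc9)c(OCc9ccccc9)c(OCc9ccccc9)c7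
F3 | step 10 | threo epoxy 3,5-bis(benzyloxy)phenyl ether, (R)-configured ether carbon, trans-epoxide carrying C8 of the lower-unit gallate | c9ccccc9COc6ccc(cc6OCc9ccccc9)[C@@H](Oc1cc(OCc9ccccc9)cc(OCc9ccccc9)c1)[C@@H]1O[C@H]1c2c(OCc9ccccc9)cc(OCc9ccccc9)c3c2O[C@H](c6ccc(OCc9ccccc9)c(OCc9ccccc9)c6)[C@H](OC(=O)c7cc(OCc9ccccc9)c(OCc9ccccc9)c(OCc9ccccc9)c7)C3
F4 | step 10 | benzyl-protected epicatechin-(4β→8)-epicatechin gallate, C3 hydroxyl and C8 of the upper unit free | O[C@@H]1[C@@H](c2c(OCc9ccccc9)cc(OCc9ccccc9)c3c2O[C@H](c6ccc(OCc9ccccc9)c(OCc9ccccc9)c6)[C@H](OC(=O)c7cc(OCc9ccccc9)c(OCc9ccccc9)c(OCc9ccccc9)c7)C3)c2c(OCc9ccccc9)cc(OCc9ccccc9)cc2O[C@@H]1c6ccc(OCc9ccccc9)c(OCc9ccccc9)c6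
F5 | step 5 | (R,E)-1-[3,4-bis(benzyloxy)phenyl]-3-(lower-unit C8)prop-2-en-1-ol, lower unit as its gallate | O[C@@H](c6ccc(OCc9ccccc9)c(OCc9ccccc9)c6)/C=C/c2c(OCc9ccccc9)cc(OCc9ccccc9)c3c2O[C@H](c6ccc(OCc9ccccc9)c(OCc9ccccc9)c6)[C@H](OC(=O)c7cc(OCc9ccccc9)c(OCc9ccccc9)c(OCc9ccccc9)c7)C3
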